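**Retrosynthetic overview**
1. The aryl–vinyl bond of the coumarate comes from a Heck coupling of an acrylate ester with 4-iodophenol. The ester C–O bond comes from acryloyl chloride and eudesm-3-en-6β-ol.
2. The axial 6β-OH comes from α-face hydride delivery to eudesm-3-en-6-one. C5–H and the C3=C4 alkene come from kinetic α-protonation of the extended dienolate of eudesm-4-en-6-one.
3. The key disconnection is C6–C7: an enoyl radical, made from the formyl C–H of a monocyclic enal, closes 6-exo onto a prenyl alkene. This one isomerisation closes ring B, creates the C6 ketone and turns the prenyl group into the isopropyl group.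
4. The enal comes from 3-methylcyclohexenone by asymmetric Cu-catalysed conjugate addition of homoprenyl Grignard (sets C10), enolate trapping with a masked formyl cation, methyl addition, and acidic unmasking with dehydration.
5. Ring A is bought and ring B is closed by the radical step. C10 then controls C7, C5 and C6 in turn.

Assumption: locants C1–C15 in the explanations are eudesmane locants (C10 quaternary carbon, C5 ring-fusion CH, C6 carbinol carbon, C7 isopropyl-bearing carbon, C3=C4 ring alkene). Systematic names use naphthalene or cyclohexane locants.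

**Step 1**
Reactants: 1 3-methylcyclohex-2-en-1-one; 2 5-bromo-2-methylpent-2-ene; 3 trimethyl orthoformate
Product: 7 (3R)-2-(dimethoxymethyl)-3-methyl-3-(4-methylpent-3-en-1-yl)cyclohexan-1-one (C2 epimers), via homoprenylmagnesium bromide 4 (not isolated), via dimethoxycarbenium tetrafluoroborate 5 (not isolated), via bromomagnesium enolate 6 (not isolated)
Conditions: (a) 2, Mg, Et2O, 35 °C; (b) Cu(OTf)2 (3 mol %), tert-leucinol-derived hydroxyalkyl N-mesityl imidazolinium hexafluorophosphate (NHC precursor, 4 mol %, the enantiomer that gives 3R), slow addition of 1, Et2O, −30 °C; (c) in a second flask 3, BF3·OEt2, CH2Cl2, −30 °C, then the enolate solution is added at −78 °C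
Reagents that add atoms: none
Why: Copper-catalysed asymmetric conjugate addition of the Grignard reagent to the β-methyl enone sets the quaternary centre C10 (3R, about 90–95 % ee expected) under ligand control, and the regiodefined magnesium enolate is then C-formylated in masked form at C5 by the small, very electrophilic dialkoxycarbenium ion (tandem conjugate addition–enolate trapping), the C2 configuration being irrelevant because this carbon becomes sp2 in step 2.

**Step 2**
Reactants: 7 (3R)-2-(dimethoxymethyl)-3-methyl-3-(4-methylpent-3-en-1-yl)cyclohexan-1-one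
Product: 9 (6R)-2,6-dimethyl-6-(4-methylpent-3-en-1-yl)cyclohex-1-ene-1-carbaldehyde, via tertiary carbinol acetal 8 (not isolated)
Conditions: MeLi, CeCl3, THF, −78 °C; then 1 M HCl, THF, 23 °C
Reagents that add atoms: methyllithium [Li]C; water O
Why: Organocerium 1,2-addition suppresses enolisation of the hindered ketone, and aqueous acid then hydrolyses the acetal and dehydrates the tertiary β-hydroxy aldehyde (aldol-type dehydration) to the conjugated tetrasubstituted enal, the thermodynamic alkene isomer, with no new stereocentre and C10 untouched.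

**Step 3 (key step)**
Reactants: 9 (6R)-2,6-dimethyl-6-(4-methylpent-3-en-1-yl)cyclohex-1-ene-1-carbaldehyde
Product: 13 (2S,4aR)-4a,8-dimethyl-2-(propan-2-yl)-3,4,4a,5,6,7-hexahydronaphthalen-1(2H)-one (eudesm-4-en-6-one), via enoyl radical 10 (not isolated), via tertiary alkyl radical 11 (not isolated), via C2-epimeric ketone mixture 12 (not isolated)
Conditions: t-C12H25SH (3 × 0.1 equiv), 1,1'-azobis(cyclohexanecarbonitrile) (3 × 0.1 equiv), degassed PhCl (0.02 M), 110 °C; then DBU (0.2 equiv), 23 °C
Reagents that add atoms: none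
Why: This is a thiol-catalysed radical-chain intramolecular hydroacylation (polarity-reversal catalysis, the reaction type that turns citronellal into menthone) in which the thiyl radical abstracts the formyl hydrogen, the enoyl σ-radical 10 cannot lose CO (that would give a vinyl radical) and adds 6-exo-trig to the less substituted prenyl carbon through a chair-like transition state with the side chain equatorial, the tertiary radical 11 takes hydrogen from the thiol so that prenyl becomes isopropyl, and DBU equilibration of the α-carbon C7 converges on the equatorial (2S) isopropyl ketone.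

**Step 4**
Reactants: 13 (2S,4aR)-4a,8-dimethyl-2-(propan-2-yl)-3,4,4a,5,6,7-hexahydronaphthalen-1(2H)-one
Product: 15 (2S,4aR,8aR)-4a,8-dimethyl-2-(propan-2-yl)-3,4,4a,5,6,8a-hexahydronaphthalen-1(2H)-one (eudesm-3-en-6-one), via potassium dienolate 14 (not isolated)
Conditions: KOt-Bu (3 equiv), THF, 0 °C, 20 min; cannulated into AcOH, THF–H2O, −78 to 0 °C; used without delay
Reagents that add atoms: none
Why: In this base-mediated enone deconjugation KOt-Bu gives the thermodynamically preferred heteroannular extended dienolate 14 by loss of a C3 proton, and fast kinetic C-protonation at the α-carbon C5 from the face opposite the axial angular methyl group sets 8aR (trans ring fusion) and leaves the C3=C4 alkene, while the short contact time spares the hindered tertiary C7–H.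

**Step 5**
Reactants: 15 (2S,4aR,8aR)-4a,8-dimethyl-2-(propan-2-yl)-3,4,4a,5,6,8a-hexahydronaphthalen-1(2H)-one
Product: 16 (1R,2S,4aR,8aR)-4a,8-dimethyl-2-(propan-2-yl)-1,2,3,4,4a,5,6,8a-octahydronaphthalen-1-ol (eudesm-3-en-6β-ol)
Conditions: LiBH(s-Bu)3, THF, −78 to −20 °C; then NaOH, H2O2, 0 °C
Reagents that add atoms: none
Why: In this diastereoselective ketone reduction with a bulky trialkylborohydride the axial β-face trajectory is blocked by the 1,3-diaxial angular methyl group, so hydride arrives equatorially from the α-face and gives the axial 6β-alcohol (1R, cis to the isopropyl group) at a temperature at which enolisation and reconjugation do not compete.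

**Step 6**
Reactants: 16 (1R,2S,4aR,8aR)-4a,8-dimethyl-2-(propan-2-yl)-1,2,3,4,4a,5,6,8a-octahydronaphthalen-1-ol; 17 acryloyl chloride
Product: 18 (1R,2S,4aR,8aR)-4a,8-dimethyl-2-(propan-2-yl)-1,2,3,4,4a,5,6,8a-octahydronaphthalen-1-yl prop-2-enoate
Conditions: Et3N, DMAP (0.2 equiv), BHT (trace), CH2Cl2, 0 to 23 °C
Reagents that add atoms: none
Why: DMAP-catalysed O-acylation with the smallest available enoyl chloride works even on hindered menthol-type alcohols and leaves the C6–O bond, and therefore every stereocentre, untouched.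

**Step 7**
Reactants: 18 (1R,2S,4aR,8aR)-4a,8-dimethyl-2-(propan-2-yl)-1,2,3,4,4a,5,6,8a-octahydronaphthalen-1-yl prop-2-enoate; 19 4-iodophenol
Product: 20 (1R,2S,4aR,8aR)-4a,8-dimethyl-2-(propan-2-yl)-1,2,3,4,4a,5,6,8a-octahydronaphthalen-1-yl (2E)-3-(4-hydroxyphenyl)prop-2-enoate (CNP0220414.1)
Conditions: Pd(OAc)2 (5 mol %), P(o-tol)3 (10 mol %), Et3N, MeCN, 80 °C
Reagents that add atoms: none
Why: Mizoroki–Heck arylation takes place only at the electron-poor terminal acrylate alkene (the hindered trisubstituted ring alkene is inert), tolerates the free phenol, and gives the E-alkene through syn insertion followed by syn β-hydride elimination.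

**Compound list**
1 | 3-methylcyclohex-2-en-1-one | CC1=CC(=O)CCC1 | starting material
2 | 5-bromo-2-methylpent-2-ene | CC(C)=CCCBr | starting material
3 | trimethyl orthoformate | COC(OC)OC | starting material
4 | (4-methylpent-3-en-1-yl)magnesium bromide | CC(C)=CCC[Mg]Br | intermediate
5 | dimethoxycarbenium tetrafluoroborate | COC=[O+]C.F[B-](F)(F)F | intermediate
6 | bromomagnesium (3R)-3-methyl-3-(4-methylpent-3-en-1-yl)cyclohex-1-en-1-olate | C[C@]1(CCC=C(C)C)CCCC(O[Mg]Br)=C1 | intermediate
7 | (3R)-2-(dimethoxymethyl)-3-methyl-3-(4-methylpent-3-en-1-yl)cyclohexan-1-one (C2 epimers) | O=C1CCC[C@](C)(CCC=C(C)C)C1C(OC)OC | intermediate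
8 | (3R)-2-(dimethoxymethyl)-1,3-dimethyl-3-(4-methylpent-3-en-1-yl)cyclohexan-1-ol (diastereomer mixture) | CC1(O)CCC[C@](C)(CCC=C(C)C)C1C(OC)OC | intermediate
9 | (6R)-2,6-dimethyl-6-(4-methylpent-3-en-1-yl)cyclohex-1-ene-1-carbaldehyde | CC1=C(C=O)[C@@](C)(CCC=C(C)C)CCC1 | intermediate
10 | (6R)-2,6-dimethyl-6-(4-methylpent-3-en-1-yl)cyclohex-1-ene-1-carbonyl radical | CC1=C([C]=O)[C@@](C)(CCC=C(C)C)CCC1 | intermediate
11 | 2-[(4aR)-4a,8-dimethyl-1-oxo-1,2,3,4,4a,5,6,7-octahydronaphthalen-2-yl]propan-2-yl radical | CC1=C2C(=O)C([C](C)C)CC[C@@]2(C)CCC1 | intermediate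
12 | (4aR)-4a,8-dimethyl-2-(propan-2-yl)-3,4,4a,5,6,7-hexahydronaphthalen-1(2H)-one (C2 epimers) | CC1=C2C(=O)C(C(C)C)CC[C@@]2(C)CCC1 | intermediate
13 | (2S,4aR)-4a,8-dimethyl-2-(propan-2-yl)-3,4,4a,5,6,7-hexahydronaphthalen-1(2H)-one | CC1=C2C(=O)[C@H](C(C)C)CC[C@@]2(C)CCC1 | intermediate
14 | potassium (2S,4aR)-4a,8-dimethyl-2-(propan-2-yl)-2,3,4,4a,5,6-hexahydronaphthalen-1-olate | CC1=CCC[C@]2(C)CC[C@@H](C(C)C)C([O-])=C12.[K+] | intermediate
15 | (2S,4aR,8aR)-4a,8-dimethyl-2-(propan-2-yl)-3,4,4a,5,6,8a-hexahydronaphthalen-1(2H)-one | CC1=CCC[C@]2(C)CC[C@@H](C(C)C)C(=O)[C@@H]12 | intermediate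
16 | (1R,2S,4aR,8aR)-4a,8-dimethyl-2-(propan-2-yl)-1,2,3,4,4a,5,6,8a-octahydronaphthalen-1-ol | CC1=CCC[C@]2(C)CC[C@@H](C(C)C)[C@@H](O)[C@@H]12 | intermediate
17 | acryloyl chloride | C=CC(=O)Cl | starting material
18 | (1R,2S,4aR,8aR)-4a,8-dimethyl-2-(propan-2-yl)-1,2,3,4,4a,5,6,8a-octahydronaphthalen-1-yl prop-2-enoate | CC1=CCC[C@]2(C)CC[C@@H](C(C)C)[C@@H](OC(=O)C=C)[C@@H]12 | intermediate
19 | 4-iodophenol | Oc1ccc(I)cc1 | starting material
20 | (1R,2S,4aR,8aR)-4a,8-dimethyl-2-(propan-2-yl)-1,2,3,4,4a,5,6,8a-octahydronaphthalen-1-yl (2E)-3-(4-hydroxyphenyl)prop-2-enoate | CC1=CCC[C@]2(C)CC[C@@H](C(C)C)[C@@H](OC(=O)/C=C/c3ccc(O)cc3)[C@@H]12 | target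

**Total step count:** 7. **Longest linear sequence:** 7.

**The three steps most likely to fail**

**Step 3.** Three things could go wrong:
- hydrogen abstraction from the hindered enal may be too slow;
- allylic hydrogen transfer may compete;
- the enoyl radical may leak through its ketenyl form and consume the thiol.

The fallback sets out from 9 and makes the same radical by selenium abstraction instead of hydrogen abstraction. Oxidation with NaClO2, NaH2PO4 and 2-methylbut-2-ene gives (6R)-2,6-dimethyl-6-(4-methylpent-3-en-1-yl)cyclohex-1-ene-1-carboxylic acid F1. Treatment with (PhSe)2 and PBu3 gives Se-phenyl (6R)-2,6-dimethyl-6-(4-methylpent-3-en-1-yl)cyclohex-1-ene-1-carboselenoate F2. Slow addition of (Me3Si)3SiH and AIBN in benzene at 80 °C then generates radical 10. After the same DBU equilibration the route is rejoined at 13.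

**Step 4.** Three things could go wrong:
- the enone may reconjugate;
- the C15 methyl group may be deprotonated instead of C3;
- C7 may partly epimerise while the enolates equilibrate.

The fallback sets out from 13 and replaces the free enolate by an isolable neutral dienol ether. Soft enolisation with t-BuMe2SiOTf and Et3N in CH2Cl2 gives tert-butyl{[(2S,4aR)-4a,8-dimethyl-2-(propan-2-yl)-2,3,4,4a,5,6-hexahydronaphthalen-1-yl]oxy}dimethylsilane F3. This is purified from any isomer and then cleaved with n-Bu4NF and AcOH in THF at −78 °C, with α-face protonation at C5. The route is rejoined at 15.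

**Step 1.** The neopentyl enolate carbon C5 may react at oxygen, or too slowly, with the carbenium salt. The fallback sets out from 6. The enolate is silylated with Me3SiCl and isolated as trimethyl{[(3R)-3-methyl-3-(4-methylpent-3-en-1-yl)cyclohex-1-en-1-yl]oxy}silane F4. This neutral nucleophile is then joined to 3 in a Mukaiyama-type acetal aldol reaction catalysed by Me3SiOTf in CH2Cl2 at −78 °C. The route is rejoined at 7.

**Further compounds**
F1 | step 3 | (6R)-2,6-dimethyl-6-(4-methylpent-3-en-1-yl)cyclohex-1-ene-1-carboxylic acid | CC1=C(C(=O)O)[C@@](C)(CCC=C(C)C)CCC1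
F2 | step 3 | Se-phenyl (6R)-2,6-dimethyl-6-(4-methylpent-3-en-1-yl)cyclohex-1-ene-1-carboselenoate | CC1=C(C(=O)[Se]c2ccccc2)[C@@](C)(CCC=C(C)C)CCC1
F3 | step 4 | tert-butyl{[(2S,4aR)-4a,8-dimethyl-2-(propan-2-yl)-2,3,4,4a,5,6-hexahydronaphthalen-1-yl]oxy}dimethylsilane | CC1=CCC[C@]2(C)CC[C@@H](C(C)C)C(O[Si](C)(C)C(C)(C)C)=C12
F4 | step 1 | trimethyl{[(3R)-3-methyl-3-(4-methylpent-3-en-1-yl)cyclohex-1-en-1-yl]oxy}silane | C[C@]1(CCC=C(C)C)CCCC(O[Si](C)(C)C)=C1
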